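**Plan**
- Retrosynthesis: remove the two benzyl ethers; open ring D between the lauroyl-bearing carbon and the adjacent hydroxyl-bearing carbon (retro-Claisen) to a 4-hydroxy-2-pyrone; cut the chroman C4–pyrone C3 bond; cut the CH2–CO bond of the pyrone side chain.
- Enabling feature: ring D has oxygen on every second carbon (three ring C–OH, with the lauroyl C=O on the carbon between two of them and chroman C4 on the carbon between the next two). It is therefore a folded 3,5,7-trioxo acid chain, which a 6-(2-oxoalkyl)-4-hydroxy-2-pyrone stores in masked form.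
- Forward: rings A, B and C come intact from (S)-liquiritigenin. Triacetic acid lactone is chain-extended with methyl laurate, joined through its C3 to chroman C4, and the pyrone is then recyclised to ring D. Debenzylation is last.
- Stereochemistry: C2 (S) comes from (S)-liquiritigenin and is never touched. C4 is created in step 4 by attack on a planar benzylic cation, and the 2,4-cis (2S,4S) epimer is separated from the trans one.

Key step: step 5

Assumption: (S)-liquiritigenin is bought as the single (2S) enantiomer; the descriptors (2S,4S) of the target describe the 2,4-cis flavan.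

Step 1
Reactants: 1 (S)-liquiritigenin
Product: 2 (2S)-7-benzyloxy-2-(4-benzyloxyphenyl)chroman-4-one
Conditions: BnOH, PPh3, DIAD, THF, 0 °C to rt
Reagents that add atoms: benzyl alcohol, OCc1ccccc1
Why: Mitsunobu etherification benzylates both phenols under neutral conditions, so the base-labile flavanone ring, which would open to the 2'-hydroxychalcone and lose the C2 configuration, should stay closed.

Step 2
Reactants: 2 (2S)-7-benzyloxy-2-(4-benzyloxyphenyl)chroman-4-one
Product: 3 (2S,4S)-7-benzyloxy-2-(4-benzyloxyphenyl)chroman-4-ol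
Conditions: NaBH4, MeOH–THF, 0 °C
Reagents that add atoms: none
Why: Carbonyl reduction with NaBH4, where axial hydride attack should give mainly the 2,4-cis alcohol; the carbinol configuration is of no consequence because C4 becomes planar in step 4, and C2 is not touched.

Step 3
Reactants: 4 4-hydroxy-6-methylpyran-2-one (triacetic acid lactone); 5 methyl laurate
Product: 7 4-hydroxy-6-(2-oxotridecyl)pyran-2-one, via dilithio dianion of triacetic acid lactone 6 (not isolated)
Conditions: 4 (2.2 equiv), LiN(iPr)2 (4.5 equiv), THF–DMPU, −78 to 0 °C; then 5 (1 equiv), 0 °C to rt; 1 M HCl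
Reagents that add atoms: none
Why: Claisen-type C-acylation of the dianion of 4, whose 6-methylene carbanion is its most nucleophilic site, by the methyl ester; the excess dianion supplies the extra base that the more acidic product consumes.

Step 4
Reactants: 3 (2S,4S)-7-benzyloxy-2-(4-benzyloxyphenyl)chroman-4-ol; 7 4-hydroxy-6-(2-oxotridecyl)pyran-2-one
Product: 8 3-[(2S,4S)-7-benzyloxy-2-(4-benzyloxyphenyl)chroman-4-yl]-4-hydroxy-6-(2-oxotridecyl)pyran-2-one
Conditions: 7 (2 equiv), TsOH·H2O (10 mol%), CH2Cl2, 0 °C to rt, slow addition of 3; chromatographic separation of the C4 epimers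
Reagents that add atoms: none
Why: Acid-catalysed SN1 (Friedel–Crafts-type) C-alkylation of the enolic C3 of the 4-hydroxy-2-pyrone by the C4 benzylic cation, which the ring oxygen (ortho) and the 7-benzyloxy group (para) of ring A stabilise; C2 is not ionised by the mild acid, while C4 is set by face selection on the planar cation, so both C4 epimers are expected and the 2,4-cis epimer 8 is isolated by chromatography.

Step 5
Reactants: 8 3-[(2S,4S)-7-benzyloxy-2-(4-benzyloxyphenyl)chroman-4-yl]-4-hydroxy-6-(2-oxotridecyl)pyran-2-one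
Product: 10 1-{3-[(2S,4S)-7-benzyloxy-2-(4-benzyloxyphenyl)chroman-4-yl]-2,4,6-trihydroxyphenyl}dodecan-1-one, via magnesium-chelated triketo methyl ester 9 (not isolated)
Conditions: Mg(OMe)2 (excess), MeOH–THF, reflux; then cold 1 M HCl
Reagents that add atoms: none
Why: Magnesium-bound methoxide should add to the lactone carbonyl and open the pyrone to the chelated methyl 3,5,7-trioxo ester 9, whose doubly activated methylene between the C5 and C7 ketones attacks the ester carbonyl; loss of methoxide and enolisation then give the aromatic acylphloroglucinol, which as its phenoxide drains the equilibria. The closest known reaction type is the Mg(OMe)2-mediated Claisen recyclisation of 6-(2-oxoalkyl)-4-hydroxy-2-pyrones to acylphloroglucinols, an intramolecular (Dieckmann-type) Claisen condensation. Ring D closes in 6-exo-trig mode, and the new bond joins the lauroyl-bearing carbon to the carbon that was the lactone carbonyl. No stereocentre is formed, and C2 and C4 of the chroman are safe because neither carries an acidic hydrogen and no bond to them is broken. The step needs C-acylation and not aldol closure: an aldol through the ester α-carbon would leave the chroman-bearing carbon quaternary, so it cannot aromatise and stays reversible, and magnesium chelation of the 1,3-dicarbonyl units holds the chain folded for the Claisen mode. Re-lactonisation to 8 is also reversible, so the aromatic product should be the only sink.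

Step 6
Reactants: 10 1-{3-[(2S,4S)-7-benzyloxy-2-(4-benzyloxyphenyl)chroman-4-yl]-2,4,6-trihydroxyphenyl}dodecan-1-one
Product: 11 1-{2,4,6-trihydroxy-3-[(2S,4S)-7-hydroxy-2-(4-hydroxyphenyl)chroman-4-yl]phenyl}dodecan-1-one
Conditions: H2 (1 atm), Pd/C (10 wt% Pd), EtOAc–MeOH, rt
Reagents that add atoms: none
Why: Catalytic hydrogenolysis of the two aryl benzyl ethers; at balloon pressure and room temperature the hydrogen-bonded aryl ketone and the cyclic benzylic C2–O bond are expected to persist, and neither stereocentre is affected.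

**Compound list**
1 | (S)-liquiritigenin, (2S)-7-hydroxy-2-(4-hydroxyphenyl)chroman-4-one | O=C1C[C@@H](c2ccc(O)cc2)Oc2cc(O)ccc12 | starting material
2 | (2S)-7-benzyloxy-2-(4-benzyloxyphenyl)chroman-4-one | O=C1C[C@@H](c2ccc(OCc3ccccc3)cc2)Oc2cc(OCc3ccccc3)ccc12 | intermediate
3 | (2S,4S)-7-benzyloxy-2-(4-benzyloxyphenyl)chroman-4-ol (2,4-cis) | O[C@H]1C[C@@H](c2ccc(OCc3ccccc3)cc2)Oc2cc(OCc3ccccc3)ccc12 | intermediate
4 | 4-hydroxy-6-methylpyran-2-one (triacetic acid lactone) | Cc1cc(O)cc(=O)o1 | starting material
5 | methyl laurate (methyl dodecanoate) | CCCCCCCCCCCC(=O)OC | starting material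
6 | dilithio dianion of 4, lithium 6-(lithiomethyl)-2-oxopyran-4-olate (not isolated) | [Li+].[Li+].[CH2-]c1cc([O-])cc(=O)o1 | intermediate
7 | 4-hydroxy-6-(2-oxotridecyl)pyran-2-one | CCCCCCCCCCCC(=O)Cc1cc(O)cc(=O)o1 | intermediate
8 | 3-[(2S,4S)-7-benzyloxy-2-(4-benzyloxyphenyl)chroman-4-yl]-4-hydroxy-6-(2-oxotridecyl)pyran-2-one | O=c1oc(CC(=O)CCCCCCCCCCC)cc(O)c1[C@H]2C[C@@H](c3ccc(OCc4ccccc4)cc3)Oc3cc(OCc4ccccc4)ccc32 | intermediate
9 | methyl 2-[(2S,4R)-7-benzyloxy-2-(4-benzyloxyphenyl)chroman-4-yl]-3,5,7-trioxooctadecanoate, magnesium chelate in the flask, chain C2 epimers; same spatial arrangement at chroman C4 as in 8, the descriptor changes only by priority (not isolated) | CCCCCCCCCCCC(=O)CC(=O)CC(=O)C(C(=O)OC)[C@H]1C[C@@H](c2ccc(OCc3ccccc3)cc2)Oc2cc(OCc3ccccc3)ccc12 | intermediate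
10 | 1-{3-[(2S,4S)-7-benzyloxy-2-(4-benzyloxyphenyl)chroman-4-yl]-2,4,6-trihydroxyphenyl}dodecan-1-one | CCCCCCCCCCCC(=O)c1c(O)cc(O)c([C@H]2C[C@@H](c3ccc(OCc4ccccc4)cc3)Oc3cc(OCc4ccccc4)ccc32)c1O | intermediate
11 | 1-{2,4,6-trihydroxy-3-[(2S,4S)-7-hydroxy-2-(4-hydroxyphenyl)chroman-4-yl]phenyl}dodecan-1-one | CCCCCCCCCCCC(=O)c1c(O)cc(O)c([C@H]2C[C@@H](c3ccc(O)cc3)Oc3cc(O)ccc32)c1O | target

**Step count**
Total: 6 steps. Longest linear sequence: 5 steps (1 → 2 → 3 → 8 → 10 → 11); the pyrone branch (4 + 5 → 7) is one step.

**Steps most likely to fail**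

Step 4: poor facial selectivity in the capture of the C4 cation. Torsionally preferred axial attack places the incoming pyrone trans to the 2-aryl group, so the wanted cis epimer may well be the lesser one. Self-alkylation of 3 through its electron-rich ring A can also compete. The fallback delivers the C4 hydrogen last instead of the carbon substituent, and it sets out from ketone 2.
- A Reformatsky reaction (Zn, methyl bromoacetate, THF) should give methyl 2-[(2S)-7-benzyloxy-2-(4-benzyloxyphenyl)-4-hydroxychroman-4-yl]acetate F1.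
- Dehydration without acid (methyl N-(triethylammoniosulfonyl)carbamate, toluene, 50 °C) should give methyl 2-[(2S)-7-benzyloxy-2-(4-benzyloxyphenyl)-2H-chromen-4-yl]acetate F2; an exocyclic alkene isomer would serve equally.
- Hydrogenation over Pd/C poisoned with 2,2'-bipyridyl, which spares aryl benzyl ethers, should add hydrogen to the face away from the 2-aryl group and give the 2,4-cis ester methyl 2-[(2S,4R)-7-benzyloxy-2-(4-benzyloxyphenyl)chroman-4-yl]acetate F3.
- Its lithium enolate (LiN(iPr)2, THF, −78 °C) is C-acetoacetylated with diketene to methyl 2-[(2S,4R)-7-benzyloxy-2-(4-benzyloxyphenyl)chroman-4-yl]-3,5-dioxohexanoate F4.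
- Lactonisation with DBU in hot toluene should give 3-[(2S,4S)-7-benzyloxy-2-(4-benzyloxyphenyl)chroman-4-yl]-4-hydroxy-6-methylpyran-2-one F5.
- Acylation of the dianion of F5 with methyl laurate 5, as in step 3, comes back to 8 as a single C4 epimer.

Step 5: slow C-acylation at the hindered ester carbonyl next to the chroman-bearing carbon, so that retro-Claisen loss of the side chain or simple return to the pyrone takes over. The fallback closes ring D before the chroman is attached and sets out from 7 and 3. The same Mg(OMe)2 recyclisation on the unhindered pyrone 7 should give 1-(2,4,6-trihydroxyphenyl)dodecan-1-one F6. Acid-catalysed Friedel–Crafts alkylation of F6 (in excess) with 3 at one of its two equivalent free ring positions (TsOH·H2O or BF3·OEt2, dioxane), with separation of the 2,4-cis epimer, comes back at 10.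

Step 3: incomplete acylation, because the acidic product quenches the dianion and the ester can be enolised or attacked at oxygen. The fallback replaces the acylation by an aldol addition and oxidation and sets out from 4. The dianion 6 is added to dodecanal (THF, −78 °C) to give 4-hydroxy-6-(2-hydroxytridecyl)pyran-2-one F7. Oxidation of the secondary alcohol with CrO3/H2SO4 in acetone (Jones oxidation, 0 °C) comes back at 7.

Further compounds
F1 | step 4 | methyl 2-[(2S)-7-benzyloxy-2-(4-benzyloxyphenyl)-4-hydroxychroman-4-yl]acetate (C4 epimers) | COC(=O)CC1(O)C[C@@H](c2ccc(OCc3ccccc3)cc2)Oc2cc(OCc3ccccc3)ccc12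
F2 | step 4 | methyl 2-[(2S)-7-benzyloxy-2-(4-benzyloxyphenyl)-2H-chromen-4-yl]acetate | COC(=O)CC1=C[C@@H](c2ccc(OCc3ccccc3)cc2)Oc2cc(OCc3ccccc3)ccc12
F3 | step 4 | methyl 2-[(2S,4R)-7-benzyloxy-2-(4-benzyloxyphenyl)chroman-4-yl]acetate | COC(=O)C[C@H]1C[C@@H](c2ccc(OCc3ccccc3)cc2)Oc2cc(OCc3ccccc3)ccc12
F4 | step 4 | methyl 2-[(2S,4R)-7-benzyloxy-2-(4-benzyloxyphenyl)chroman-4-yl]-3,5-dioxohexanoate | CC(=O)CC(=O)C(C(=O)OC)[C@H]1C[C@@H](c2ccc(OCc3ccccc3)cc2)Oc2cc(OCc3ccccc3)ccc12
F5 | step 4 | 3-[(2S,4S)-7-benzyloxy-2-(4-benzyloxyphenyl)chroman-4-yl]-4-hydroxy-6-methylpyran-2-one | Cc1cc(O)c([C@H]2C[C@@H](c3ccc(OCc4ccccc4)cc3)Oc3cc(OCc4ccccc4)ccc32)c(=O)o1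
F6 | step 5 | 1-(2,4,6-trihydroxyphenyl)dodecan-1-one | CCCCCCCCCCCC(=O)c1c(O)cc(O)cc1O
F7 | step 3 | 4-hydroxy-6-(2-hydroxytridecyl)pyran-2-one | CCCCCCCCCCCC(O)Cc1cc(O)cc(=O)o1
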